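**Plan**

1. Retrosynthesis: the C8 ester C–O bond is cut first (ester formed with inversion from an 8α-alcohol), then C10–H (from a 10(14)-alkene, itself from a C10 tertiary alcohol). In the hydroazulenone the C1–C5 bond is then cut and C5–C10 re-formed, which returns the cyclopentenone (C1–C5) to ring A of a 10-epi-eudesma-1,4-dien-3-one. That is opened at C1–C10 and C4=C5 (Robinson annulation with ethyl vinyl ketone) to a cyclohexanone reached from (S)-carvone by α′-oxygenation and 1,3-carbonyl transposition.
2. Forward order: the carvone ring becomes ring B (C5–C10), ring A is annulated, and one photochemical event then contracts six-membered ring A to the cyclopentenone and, by the same bond shift, enlarges ring B to the seven-membered ring.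
3. Enabling feature: the 2-methylcyclopent-2-enone C1–C2–C3(=O)–C4(CH3)=C5, whose sp3 ring-fusion carbon C1 carries the methyl-bearing C10, is the footprint of a 4-methyl cross-conjugated cyclohexadienone with quaternary C10. The C4 methyl steers the rearrangement to the fused five/seven product.
4. Stereochemistry: C7 comes from (S)-carvone; the C8 oxygen is set trans to it (Rubottom oxidation); quaternary C10 is set by the Robinson annulation; C1 follows stereospecifically from C10 in the key step; the final C10 is set by hydrogenation directed by the 8α-hydroxyl; C8 is inverted in the closing Mitsunobu esterification.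

Key step: step 10

Remark: locants C1–C15 are those of the eudesmane/guaiane skeleton; α/β refer to the drawing in which the C7 side chain is β (H-7 α). Ketone 7 is taken on as its C2-epimer mixture, which is of no consequence because C2 becomes quaternary in step 6.

**Step 1**
Reactants: 1 (S)-(+)-carvone
Product: 3 (5R,6R)-2-methyl-5-(prop-1-en-2-yl)-6-[(triisopropylsilyl)oxy]cyclohex-2-en-1-one, via silyl dienol ether 2 (not isolated)
Conditions: LiN(iPr)2, THF, −78 °C; iPr3SiOTf, −78 to 0 °C; then mCPBA, NaHCO3, CH2Cl2, −20 to 0 °C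
Reagents that add atoms: triisopropylsilyl trifluoromethanesulfonate, CC(C)[Si](C(C)C)(C(C)C)OS(=O)(=O)C(F)(F)F; 3-chloroperoxybenzoic acid, OOC(=O)c1cccc(Cl)c1
Why: Kinetic α′-deprotonation at C6 and O-silylation give the cross-conjugated 2-silyloxy diene, whose Rubottom oxidation (epoxidation of the electron-rich enol ether, ring opening, 1,4-silyl shift) should give the α′-silyloxy enone with oxygen entering anti to the adjacent C5 isopropenyl group (5,6-trans).

**Step 2**
Reactants: 3 (5R,6R)-2-methyl-5-(prop-1-en-2-yl)-6-[(triisopropylsilyl)oxy]cyclohex-2-en-1-one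
Product: 4 (1S,3R,4R,6S)-1-methyl-4-(prop-1-en-2-yl)-3-[(triisopropylsilyl)oxy]-7-oxabicyclo[4.1.0]heptan-2-one
Conditions: H2O2 (30 % aq.), NaOH (cat.), MeOH, 0 °C
Reagents that add atoms: hydrogen peroxide, OO
Why: Weitz–Scheffer (nucleophilic) epoxidation of the enone, in which hydroperoxide should add to the β-carbon anti to the isopropenyl group as it does with carvone; the two new centres are destroyed again in steps 3 and 4.

**Step 3**
Reactants: 4 (1S,3R,4R,6S)-1-methyl-4-(prop-1-en-2-yl)-3-[(triisopropylsilyl)oxy]-7-oxabicyclo[4.1.0]heptan-2-one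
Product: 5 (1S,4S,5R)-2-methyl-5-(prop-1-en-2-yl)-4-[(triisopropylsilyl)oxy]cyclohex-2-en-1-ol
Conditions: N2H4·H2O, AcOH (cat.), MeOH, 0 °C to rt
Reagents that add atoms: none
Why: Wharton transposition, in which condensation with hydrazine and loss of N2 with opening of the epoxide should turn the old carbonyl carbon into an alkene CH and leave the epoxide oxygen as an allylic alcohol whose configuration is retained from the epoxide.

**Step 4**
Reactants: 5 (1S,4S,5R)-2-methyl-5-(prop-1-en-2-yl)-4-[(triisopropylsilyl)oxy]cyclohex-2-en-1-ol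
Product: 6 (4S,5R)-2-methyl-5-(prop-1-en-2-yl)-4-[(triisopropylsilyl)oxy]cyclohex-2-en-1-one
Conditions: Dess–Martin periodinane, CH2Cl2, rt
Reagents that add atoms: none
Why: Dess–Martin oxidation of the secondary allylic alcohol should give the transposed enone, a γ-silyloxy isomer of 3, without touching the silyl ether or the isopropenyl group.

**Step 5**
Reactants: 6 (4S,5R)-2-methyl-5-(prop-1-en-2-yl)-4-[(triisopropylsilyl)oxy]cyclohex-2-en-1-one
Product: 7 (2R,4S,5R)-2-methyl-5-(prop-1-en-2-yl)-4-[(triisopropylsilyl)oxy]cyclohexan-1-one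
Conditions: LiBH(s-Bu)3, THF, −78 °C; then H2O
Reagents that add atoms: none
Why: Conjugate (1,4) hydride reduction of the β-unsubstituted enone by the bulky borohydride, as known for carvone, should give the saturated ketone and leave the isopropenyl group alone; the configuration at C2 set on protonation is irrelevant.

**Step 6**
Reactants: 7 (2R,4S,5R)-2-methyl-5-(prop-1-en-2-yl)-4-[(triisopropylsilyl)oxy]cyclohexan-1-one; 8 ethyl vinyl ketone
Product: 10 8α-[(triisopropylsilyl)oxy]-10-epi-eudesma-4,11-dien-3-one (7αH, 10α-methyl), via Michael adduct 9 (not isolated)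
Conditions: KOH, EtOH, 0 °C to rt; then reflux
Reagents that add atoms: ethyl vinyl ketone 8, C=CC(=O)CC
Why: Robinson annulation, in which the more substituted enolate should add to the enone by axial attack on the conformer with equatorial isopropenyl and silyloxy groups, on the face opposite the 1,3-related silyloxy group, so that the 3-oxopentyl chain ends cis and the methyl trans to the isopropenyl group (the outcome known for dihydrocarvone, which gives 10-epi-α-cyperone), and aldol condensation then closes ring A.

**Step 7**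
Reactants: 10 8α-[(triisopropylsilyl)oxy]-10-epi-eudesma-4,11-dien-3-one
Product: 11 11-hydroxy-8α-[(triisopropylsilyl)oxy]-10-epi-eudesm-4-en-3-one
Conditions: Co(acac)2 (cat.), PhSiH3, O2 (1 atm), THF, rt
Reagents that add atoms: dioxygen, O=O
Why: Mukaiyama hydration (hydrogen-atom transfer from a cobalt hydride to the 1,1-disubstituted alkene, trapping of the tertiary radical by O2, reduction of the peroxide) should be Markovnikov-selective and leave the tetrasubstituted enone untouched; no stereocentre is formed.

**Step 8**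
Reactants: 11 11-hydroxy-8α-[(triisopropylsilyl)oxy]-10-epi-eudesm-4-en-3-one; 12 acetic anhydride
Product: 13 11-acetoxy-8α-[(triisopropylsilyl)oxy]-10-epi-eudesm-4-en-3-one
Conditions: Ac2O, DMAP, Et3N, CH2Cl2, 40 °C
Reagents that add atoms: acetic anhydride 12, CC(=O)OC(C)=O
Why: DMAP-catalysed acylation of the tertiary alcohol installs the C11 acetate of the target while no other hydroxyl is free, and it keeps this oxygen from competing for the C10 cation in step 10.

**Step 9**
Reactants: 13 11-acetoxy-8α-[(triisopropylsilyl)oxy]-10-epi-eudesm-4-en-3-one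
Product: 14 11-acetoxy-8α-[(triisopropylsilyl)oxy]-10-epi-eudesma-1,4-dien-3-one
Conditions: DDQ, 1,4-dioxane, reflux
Reagents that add atoms: none
Why: DDQ dehydrogenation of the 4-en-3-one through its 2,4-dienol (hydride abstraction at C1) should introduce the C1=C2 bond and complete the cross-conjugated dienone chromophore without touching a stereocentre.

**Step 10**
Reactants: 14 11-acetoxy-8α-[(triisopropylsilyl)oxy]-10-epi-eudesma-1,4-dien-3-one
Product: 15 11-acetoxy-10β-hydroxy-8α-[(triisopropylsilyl)oxy]-1βH,7αH-guai-4-en-3-one (C14 methyl α)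
Conditions: hν (medium-pressure Hg lamp, Pyrex filter), AcOH/H2O/MeCN, N2, 20 °C
Reagents that add atoms: water, O
Why: n→π* excitation, bonding between the two β-carbons C1 and C5 and electronic demotion should give the bicyclo[3.1.0] zwitterion (cyclopropane C1–C5–C10, oxyallyl C2–C3–C4), which acetic acid protonates on oxygen; the cyclopropylcarbinyl cation then opens by cleavage of C5–C10 while water attacks C10 from the side opposite C5, and the enol ketonises to the C3 ketone. The closest known reaction type is the photorearrangement of 4-methyl cross-conjugated cyclohexadienones of the santonin type to 10-hydroxy-hydroazulen-3-ones in aqueous acetic acid. The five-membered ring (C1–C2–C3–C4–C5) is closed by the excited-state C1–C5 bond formation, a disrotatory 4π-type closure whose termini are held in ring A; the seven-membered ring is not closed but arises when the C5–C10 bond shared by the cyclopropane and ring B is cut, so that ring B takes up C1. C1 is set stereospecifically by C10 of 14, because ring B forces the cyclopropane to form with the methyl endo and C9 exo, which puts H-1 β (cis to the C7 side chain) in the 10α-methyl series; C10 is set by inversion in the SN2-like opening, giving the 10β-hydroxyl cis to H-1. The step needs the fused five/seven mode of opening over the spiro mode and over collapse to the lumiketone: the C4 methyl stabilises positive charge at C4 and so directs cleavage of C5–C10, and the protic acidic medium intercepts the zwitterion.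

**Step 11**
Reactants: 15 11-acetoxy-10β-hydroxy-8α-[(triisopropylsilyl)oxy]-1βH,7αH-guai-4-en-3-one
Product: 16 11-acetoxy-8α-[(triisopropylsilyl)oxy]-1βH,7αH-guaia-4,10(14)-dien-3-one
Conditions: SOCl2, pyridine, −20 to 0 °C
Reagents that add atoms: none
Why: Dehydration of the tertiary alcohol through its chlorosulfite by pyridine-mediated anti E2 elimination should spare C1, because H-1 is syn to the leaving group, and take a methyl hydrogen to give the exocyclic alkene; elimination toward C9 instead would be harmless, since step 13 sets C10 from the same face whichever of these two positions the double bond occupies.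

**Step 12**
Reactants: 16 11-acetoxy-8α-[(triisopropylsilyl)oxy]-1βH,7αH-guaia-4,10(14)-dien-3-one
Product: 17 11-acetoxy-8α-hydroxy-1βH,7αH-guaia-4,10(14)-dien-3-one
Conditions: HF·pyridine, THF, 0 °C to rt
Reagents that add atoms: none
Why: Fluoride-mediated silyl ether cleavage should free the 8α-hydroxyl under mildly acidic conditions in which the C11 acetate does not migrate and the γ-centre C1 of the enone is not epimerised.

**Step 13**
Reactants: 17 11-acetoxy-8α-hydroxy-1βH,7αH-guaia-4,10(14)-dien-3-one
Product: 18 11-acetoxy-8α-hydroxy-1βH,7αH,10αH-guai-4-en-3-one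
Conditions: [Ir(cod)(PCy3)(py)]PF6 (cat.), H2 (1 atm), CH2Cl2, 0 °C to rt
Reagents that add atoms: none
Why: Hydroxyl-directed homogeneous hydrogenation, in which coordination of the homoallylic 8α-hydroxyl to the cationic iridium catalyst should deliver H2 to the α face of the 10(14)-alkene and so set C10 with H α and the methyl β (trans to the hydroxyl), while the tetrasubstituted conjugated C4=C5 bond is left alone.

**Step 14**
Reactants: 18 11-acetoxy-8α-hydroxy-1βH,7αH,10αH-guai-4-en-3-one; 19 methacrylic acid
Product: 20 11-acetoxy-8β-(methacryloyloxy)-1βH,7αH,10αH-guai-4-en-3-one, the target, (1R,7S,8R,10S)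
Conditions: methacrylic acid, PPh3, DIAD, toluene, 0 °C to rt
Reagents that add atoms: methacrylic acid 19, C=C(C)C(=O)O
Why: Mitsunobu esterification, in which methacrylate should displace the oxyphosphonium derived from the 8α-alcohol in an SN2 step with inversion to give the 8β-ester cis to the C7 side chain and the C10 methyl (the inversion of menthol-type alcohols is the precedent).

**Compound list**

1 | (S)-(+)-carvone | CC1=CC[C@@H](CC1=O)C(C)=C | starting material
2 | triisopropyl{[(3S)-6-methyl-3-(prop-1-en-2-yl)cyclohexa-1,5-dien-1-yl]oxy}silane | CC1=CC[C@H](C(C)=C)C=C1O[Si](C(C)C)(C(C)C)C(C)C | intermediate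
3 | (5R,6R)-2-methyl-5-(prop-1-en-2-yl)-6-[(triisopropylsilyl)oxy]cyclohex-2-en-1-one | CC(C)[Si](C(C)C)(C(C)C)O[C@H]1C(=O)C(C)=CC[C@@H]1C(C)=C | intermediate
4 | (1S,3R,4R,6S)-1-methyl-4-(prop-1-en-2-yl)-3-[(triisopropylsilyl)oxy]-7-oxabicyclo[4.1.0]heptan-2-one | CC(C)[Si](C(C)C)(C(C)C)O[C@H]1C(=O)[C@@]2(C)O[C@H]2C[C@@H]1C(C)=C | intermediate
5 | (1S,4S,5R)-2-methyl-5-(prop-1-en-2-yl)-4-[(triisopropylsilyl)oxy]cyclohex-2-en-1-ol | CC(C)[Si](C(C)C)(C(C)C)O[C@H]1C=C(C)[C@@H](O)C[C@@H]1C(C)=C | intermediate
6 | (4S,5R)-2-methyl-5-(prop-1-en-2-yl)-4-[(triisopropylsilyl)oxy]cyclohex-2-en-1-one | CC(C)[Si](C(C)C)(C(C)C)O[C@H]1C=C(C)C(=O)C[C@@H]1C(C)=C | intermediate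
7 | (2R,4S,5R)-2-methyl-5-(prop-1-en-2-yl)-4-[(triisopropylsilyl)oxy]cyclohexan-1-one (major C2 epimer) | CC(C)[Si](C(C)C)(C(C)C)O[C@H]1C[C@@H](C)C(=O)C[C@@H]1C(C)=C | intermediate
8 | ethyl vinyl ketone (pent-1-en-3-one) | C=CC(=O)CC | starting material
9 | (2S,4S,5R)-2-methyl-2-(3-oxopentyl)-5-(prop-1-en-2-yl)-4-[(triisopropylsilyl)oxy]cyclohexan-1-one | CC(C)[Si](C(C)C)(C(C)C)O[C@H]1C[C@](C)(CCC(=O)CC)C(=O)C[C@@H]1C(C)=C | intermediate
10 | 8α-[(triisopropylsilyl)oxy]-10-epi-eudesma-4,11-dien-3-one (7αH, 10α-methyl) | CC(C)[Si](C(C)C)(C(C)C)O[C@H]1C[C@]2(C)CCC(=O)C(C)=C2C[C@@H]1C(C)=C | intermediate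
11 | 11-hydroxy-8α-[(triisopropylsilyl)oxy]-10-epi-eudesm-4-en-3-one | CC(C)[Si](C(C)C)(C(C)C)O[C@H]1C[C@]2(C)CCC(=O)C(C)=C2C[C@@H]1C(C)(C)O | intermediate
12 | acetic anhydride | CC(=O)OC(C)=O | starting material
13 | 11-acetoxy-8α-[(triisopropylsilyl)oxy]-10-epi-eudesm-4-en-3-one | CC(C)[Si](C(C)C)(C(C)C)O[C@H]1C[C@]2(C)CCC(=O)C(C)=C2C[C@@H]1C(C)(C)OC(C)=O | intermediate
14 | 11-acetoxy-8α-[(triisopropylsilyl)oxy]-10-epi-eudesma-1,4-dien-3-one | CC(C)[Si](C(C)C)(C(C)C)O[C@H]1C[C@]2(C)C=CC(=O)C(C)=C2C[C@@H]1C(C)(C)OC(C)=O | intermediate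
15 | 11-acetoxy-10β-hydroxy-8α-[(triisopropylsilyl)oxy]-1βH,7αH-guai-4-en-3-one | CC(C)[Si](C(C)C)(C(C)C)O[C@H]1C[C@](C)(O)[C@H]2CC(=O)C(C)=C2C[C@@H]1C(C)(C)OC(C)=O | intermediate
16 | 11-acetoxy-8α-[(triisopropylsilyl)oxy]-1βH,7αH-guaia-4,10(14)-dien-3-one | CC(C)[Si](C(C)C)(C(C)C)O[C@H]1CC(=C)[C@H]2CC(=O)C(C)=C2C[C@@H]1C(C)(C)OC(C)=O | intermediate
17 | 11-acetoxy-8α-hydroxy-1βH,7αH-guaia-4,10(14)-dien-3-one | O[C@H]1CC(=C)[C@H]2CC(=O)C(C)=C2C[C@@H]1C(C)(C)OC(C)=O | intermediate
18 | 11-acetoxy-8α-hydroxy-1βH,7αH,10αH-guai-4-en-3-one | O[C@H]1C[C@H](C)[C@H]2CC(=O)C(C)=C2C[C@@H]1C(C)(C)OC(C)=O | intermediate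
19 | methacrylic acid | C=C(C)C(=O)O | starting material
20 | 11-acetoxy-8β-(methacryloyloxy)-1βH,7αH,10αH-guai-4-en-3-one, (1R,7S,8R,10S) | C=C(C)C(=O)O[C@@H]1C[C@H](C)[C@H]2CC(=O)C(C)=C2C[C@@H]1C(C)(C)OC(C)=O | target

**Step count and risks**

Total step count: 14. Longest linear sequence: 14 steps, from 1.

Steps most likely to fail:

Step 14 (Mitsunobu esterification). The SN2 displacement at C8 has to bring the carboxylate in cis to the bulky C7 substituent, so elimination toward C9 or participation of the neighbouring C11 acetate carbonyl (acetyl transfer to O8) can overtake ester formation. The fallback sets out from 18 and comes back at 20. Dess–Martin oxidation of 18 should give 11-acetoxy-1βH,7αH,10αH-guai-4-ene-3,8-dione F1. NaBH4 in MeOH/CH2Cl2 at −78 °C should reduce the saturated cycloheptanone faster than the conjugated cyclopentenone and attack the α face, away from the C7 substituent, to give 11-acetoxy-8β-hydroxy-1βH,7αH,10αH-guai-4-en-3-one F2. Acylation of F2 with methacrylic anhydride, Et3N and DMAP should then give 20.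

Step 6 (Robinson annulation). Facial control at the new quaternary C10, the centre that later fixes C1, may be lost, enolisation may go toward the CH2 side, or ethyl vinyl ketone may oligomerise under base. The fallback sets out from 7 and comes back at 9. Condensation of 7 with (S)-1-phenylethylamine in toluene with azeotropic removal of water should give the N-[(S)-1-phenylethyl] imine of 7 F3. Its more substituted secondary enamine tautomer should add to ethyl vinyl ketone under neutral conditions (THF, rt), the auxiliary reinforcing attack on the β face (chiral-imine Michael addition), to give the N-[(S)-1-phenylethyl] imine of 9 F4. Aqueous acetic acid should hydrolyse F4 to 9, which is then cyclised and dehydrated with NaOMe in MeOH to 10.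

Step 3 (Wharton transposition). Hydrazone formation at the hindered α-silyloxy ketone may be slow, and the fragmentation may be diverted into reduction or pyrazoline formation. The fallback sets out from 4 and comes back at 5. NaBH4 reduction of 4 (MeOH, 0 °C; hydride anti to the silyloxy group, the new centre being lost again) should give (1R,3R,4R,6S)-1-methyl-4-(prop-1-en-2-yl)-3-[(triisopropylsilyl)oxy]-7-oxabicyclo[4.1.0]heptan-2α-ol F5. Acylation with 1,1′-thiocarbonyldiimidazole should give the O-(imidazol-1-ylthiocarbonyl) derivative of F5 F6. Bu3SnH and AIBN in toluene at 80 °C should then give 5: the carbon radical next to the epoxide opens it and the resulting alkoxyl radical is reduced (radical epoxide fragmentation).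

**Further compounds**

F1 | step 14 | 11-acetoxy-1βH,7αH,10αH-guai-4-ene-3,8-dione | O=C1C[C@H](C)[C@H]2CC(=O)C(C)=C2C[C@@H]1C(C)(C)OC(C)=O
F2 | step 14 | 11-acetoxy-8β-hydroxy-1βH,7αH,10αH-guai-4-en-3-one | O[C@@H]1C[C@H](C)[C@H]2CC(=O)C(C)=C2C[C@@H]1C(C)(C)OC(C)=O
F3 | step 6 | N-[(S)-1-phenylethyl] imine of 7 | CC(C)[Si](C(C)C)(C(C)C)O[C@H]1C[C@@H](C)/C(=N/[C@@H](C)c2ccccc2)C[C@@H]1C(C)=C
F4 | step 6 | N-[(S)-1-phenylethyl] imine of 9 | CC(C)[Si](C(C)C)(C(C)C)O[C@H]1C[C@](C)(CCC(=O)CC)/C(=N/[C@@H](C)c2ccccc2)C[C@@H]1C(C)=C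
F5 | step 3 | (1R,3R,4R,6S)-1-methyl-4-(prop-1-en-2-yl)-3-[(triisopropylsilyl)oxy]-7-oxabicyclo[4.1.0]heptan-2α-ol (hydroxyl cis to the epoxide oxygen) | CC(C)[Si](C(C)C)(C(C)C)O[C@H]1[C@@H](O)[C@@]2(C)O[C@H]2C[C@@H]1C(C)=C
F6 | step 3 | O-(imidazol-1-ylthiocarbonyl) derivative of F5 | CC(C)[Si](C(C)C)(C(C)C)O[C@H]1[C@@H](OC(=S)n2ccnc2)[C@@]3(C)O[C@H]3C[C@@H]1C(C)=C
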